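The C5=C6 enol-lactone alkene is treated as a dehydrated vinylogous aldol: C6 is the γ-carbon of the C7=C11 butenolide ring and C5 sits on the quaternary, non-enolisable C4 of the oxolane ring. Step 15 joins C5 to C6 by an intramolecular vinylogous Mukaiyama aldol addition, which closes the ten-membered carbocycle and regenerates the butenolide in one operation; mesylation and elimination then give the alkene. The precursor is a 2-triisopropylsilyloxyfuran (C6, C7, C11, C12) linked through C8–C10, carrying both oxygenated stereocentres, to a trans-2,5-disubstituted oxolane whose C4 bears the aldehyde. (S)-Linalool supplies C4; epoxidation, a boron aldol and a chelate-controlled methyl addition set C1, C8 and C10.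

Key step: step 15

Numbering: germacrane numbers are used throughout (C1 oxolane CH, C2 and C3 oxolane CH2, C4 oxolane quaternary carbon, C5, C6, C7=C11 butenolide alkene, C8 acyloxy carbinol, C9 CH2, C10 tertiary carbinol, C12 lactone carbonyl, C13 oxymethyl). TES = triethylsilyl, TBDPS = tert-butyldiphenylsilyl, TIPS = triisopropylsilyl.
Assumption: 24 and 25 are drawn as the 5S,6S (anti) isomers; the outcome at C5 and C6 cannot be predicted with confidence and does not matter, because both centres become sp2 in step 16.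

Step 1
Reactants: 1 (S)-(+)-linalool
Product: 3 trans-furanoid linalool oxide 2-[(2S,5S)-5-ethenyl-5-methyloxolan-2-yl]propan-2-ol, via epoxylinalool 2 (not isolated)
Conditions: D-fructose-derived Shi ketone (0.3 equiv), KHSO5 (as 2KHSO5·KHSO4·K2SO4), K2CO3, Bu4NHSO4, MeCN/CH2(OMe)2/aq. Na2B4O7 buffer, 0 °C; then camphorsulfonic acid (0.1 equiv), CH2Cl2, 0 °C → rt
Reagents that add atoms: potassium peroxymonosulfate KHSO5, [K+].[O-]S(=O)(=O)OO
Why: Shi asymmetric epoxidation (chiral dioxirane, spiro transition state) oxidises only the electron-rich trisubstituted alkene and should give the 6R epoxide 2; acid-catalysed 5-exo-tet opening by the tertiary hydroxyl inverts that carbon, setting C1 as S with the hydroxypropyl group trans to the vinyl group, and the minor six-membered ether is removed by chromatography.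

Step 2
Reactants: 3 trans-furanoid linalool oxide
Product: 4 (2S,5S)-2-ethenyl-2-methyl-5-(prop-1-en-2-yl)oxolane
Conditions: POCl3, pyridine, 0 °C → rt
Reagents that add atoms: none
Why: E2 dehydration of the tertiary alcohol through its dichlorophosphate; removal of one of six methyl hydrogens is favoured over the single hindered α-oxygenated ring hydrogen, so the isopropenyl isomer should predominate and no stereocentre is touched.

Step 3
Reactants: 4 isopropenyl oxolane
Product: 6 methyl ketone 1-[(2S,5S)-5-ethenyl-5-methyloxolan-2-yl]ethan-1-one, via oxirane 5 (not isolated)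
Conditions: mCPBA (1.05 equiv), NaHCO3, CH2Cl2, 0 °C; then H5IO6, THF/H2O, 0 °C
Reagents that add atoms: mCPBA, O=C(OO)c1cccc(Cl)c1; water, O (the carbonyl oxygen is the epoxide oxygen or, after acid opening at the tertiary carbon, a water oxygen)
Why: Prilezhaev epoxidation is selective for the more nucleophilic 1,1-disubstituted alkene over the monosubstituted vinyl group on the quaternary, oxygenated C4, and periodic acid cleaves the terminal epoxide through its diol (Malaprade-type cleavage) to the methyl ketone; short, cold treatment keeps the α-oxygenated C1 from epimerising.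

Step 4
Reactants: 7 diethyl furan-3,4-dicarboxylate
Product: 8 furan-3,4-diyldimethanol
Conditions: LiAlH4, THF, 0 °C → rt
Reagents that add atoms: none
Why: Hydride reduction of both esters to primary alcohols with LiAlH4.

Step 5
Reactants: 8 furan-3,4-diyldimethanol
Product: 9 [4-({[tert-butyl(diphenyl)silyl]oxy}methyl)furan-3-yl]methanol
Conditions: NaH (1.0 equiv), THF, 0 °C; TBDPSCl (1.0 equiv), rt
Reagents that add atoms: tert-butyl(chloro)diphenylsilane, CC(C)(C)[Si](Cl)(c1ccccc1)c1ccccc1
Why: Monosilylation of a symmetric diol through its monosodium alkoxide; the bulky, weakly basic TBDPS ether is chosen for C13 because it resists BF3 in step 15 and outlasts the TES ethers in step 17.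

Step 6
Reactants: 9 mono-TBDPS ether
Product: 10 4-({[tert-butyl(diphenyl)silyl]oxy}methyl)furan-3-carbaldehyde
Conditions: activated MnO2, CH2Cl2, rt
Reagents that add atoms: none
Why: MnO2 oxidises the furylic (heteroaryl) carbinol to the aldehyde without over-oxidation.

Step 7
Reactants: 10 furan aldehyde
Product: 11 5-bromo-4-({[tert-butyl(diphenyl)silyl]oxy}methyl)furan-3-carbaldehyde
Conditions: NBS, DMF, 0 °C → rt, dark
Reagents that add atoms: N-bromosuccinimide, O=C1CCC(=O)N1Br
Why: Electrophilic aromatic bromination; the formyl group deactivates the α-position next to it (future C6) and the alkyl substituent activates its own neighbour, so bromine should enter only at future C12, marking the carbon that becomes the lactone carbonyl.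

Step 8
Reactants: 6 methyl ketone; 11 bromofuran aldehyde
Product: 14 (8S)-β-hydroxy ketone (3S)-3-[5-bromo-4-({[tert-butyl(diphenyl)silyl]oxy}methyl)furan-3-yl]-1-[(2S,5S)-5-ethenyl-5-methyloxolan-2-yl]-3-hydroxypropan-1-one, via boron enolate 12 (not isolated), via boron aldolate 13 (not isolated)
Conditions: (+)-Ipc2BCl (1.4 equiv), Et3N, Et2O, 0 °C; 11, −78 → −20 °C; then MeOH, pH 7 buffer, 30% H2O2, 0 °C
Reagents that add atoms: none
Why: Paterson boron aldol: the chloroborane enolises the ketone on the methyl side only, and the isopinocampheyl ligands should direct the enolate to the Si face of the aldehyde in a cyclic six-membered transition state, giving 8S by reagent control; the C8 epimer, if formed, is separable at this stage.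

Step 9
Reactants: 14 β-hydroxy ketone
Product: 15 C8 triethylsilyl ether of 14
Conditions: TESCl, imidazole, DMF, 0 °C → rt
Reagents that add atoms: chlorotriethylsilane, CC[Si](Cl)(CC)CC
Why: O-Silylation under conditions too mild for retro-aldol or β-elimination; the non-chelating silyl ether removes the C8 oxygen as a competing chelation site in step 10.

Step 10
Reactants: 15 β-silyloxy ketone
Product: 16 (2R,4S)-4-[5-bromo-4-({[tert-butyl(diphenyl)silyl]oxy}methyl)furan-3-yl]-2-[(2S,5S)-5-ethenyl-5-methyloxolan-2-yl]-4-[(triethylsilyl)oxy]butan-2-ol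
Conditions: MeMgBr (3 equiv), THF, −78 °C; aq. NH4Cl
Reagents that add atoms: methylmagnesium bromide, C[Mg]Br
Why: Chelation-controlled Grignard addition (Cram chelate model): magnesium bridges the ketone and oxolane oxygens and methyl attacks from the side of the C1 hydrogen, not of the C2 methylene, which should give 10R; the furyl bromide is inert at −78 °C.

Step 11
Reactants: 16 tertiary alcohol
Product: 17 bis-TES ether, C8 and C10 O-triethylsilyl derivative of 16
Conditions: TESOTf, 2,6-lutidine, CH2Cl2, −78 → 0 °C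
Reagents that add atoms: triethylsilyl trifluoromethanesulfonate, CC[Si](CC)(CC)OS(=O)(=O)C(F)(F)F
Why: Silyl triflate silylation of the hindered tertiary alcohol; the hydroxyl is masked because with BF3 it would generate Brønsted acid and destroy the silyloxyfuran in step 15.

Step 12
Reactants: 17 bromofuran
Product: 20 butenolide 3-({[tert-butyl(diphenyl)silyl]oxy}methyl)-4-{(1S,3R)-3-[(2S,5S)-5-ethenyl-5-methyloxolan-2-yl]-1,3-bis[(triethylsilyl)oxy]butyl}furan-2(5H)-one, via furyllithium 18 (not isolated), via lithium furylborate 19 (not isolated)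
Conditions: B(OiPr)3 (1.5 equiv), then n-BuLi (1.2 equiv), THF/toluene, −78 °C; 30% H2O2, aq. NaHCO3, 0 °C; then Et3N (cat.), CH2Cl2, rt
Reagents that add atoms: hydrogen peroxide, OO
Why: Bromine–lithium exchange with in situ borate trapping (which outruns oxygen-to-carbon silyl migration), oxidation of the C–B bond to the 2-hydroxyfuran and amine-mediated tautomerisation should give the conjugated butenolide with its carbonyl at the carbon that carried bromine.

Step 13
Reactants: 20 vinyl butenolide
Product: 22 butenolide aldehyde (2S,5S)-5-{(2R,4S)-4-[4-({[tert-butyl(diphenyl)silyl]oxy}methyl)-5-oxo-2,5-dihydrofuran-3-yl]-2,4-bis[(triethylsilyl)oxy]butan-2-yl}-2-methyloxolane-2-carbaldehyde, via vicinal diol 21 (not isolated)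
Conditions: OsO4 (2 mol %), NaIO4 (4 equiv), 2,6-lutidine, 1,4-dioxane/H2O, rt
Reagents that add atoms: sodium periodate (terminal oxidant; the aldehyde oxygen reaches C5 through OsO4), [Na+].[O-]I(=O)(=O)=O
Why: Lemieux–Johnson cleavage: OsO4 dihydroxylates only the monosubstituted vinyl group, the tetrasubstituted electron-poor butenolide alkene being inert, and periodate cleaves the diol; the aldehyde has no α-hydrogen and cannot epimerise.

Step 14
Reactants: 22 butenolide aldehyde
Product: 23 silyloxyfuran aldehyde (2S,5S)-5-{(2R,4S)-4-[4-({[tert-butyl(diphenyl)silyl]oxy}methyl)-5-{[tri(propan-2-yl)silyl]oxy}furan-3-yl]-2,4-bis[(triethylsilyl)oxy]butan-2-yl}-2-methyloxolane-2-carbaldehyde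
Conditions: TIPSOTf (1.3 equiv), Et3N (3 equiv), CH2Cl2, −78 → 0 °C; cold aq. NaHCO3, filtration through Et3N-deactivated silica
Reagents that add atoms: triisopropylsilyl trifluoromethanesulfonate, CC(C)[Si](OS(=O)(=O)C(F)(F)F)(C(C)C)C(C)C
Why: Soft enolisation of the butenolide at C6 and O-silylation give the 2-silyloxyfuran (silyl dienol ether formation); excess amine, the bulky silyl group and low temperature keep free silyl triflate from activating the hindered, non-enolisable aldehyde.

Step 15
Reactants: 23 silyloxyfuran aldehyde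
Product: 24 ten-membered hydroxy butenolide (1S,4S,5S,6S,8S,10R)-13-[tert-butyl(diphenyl)silyloxy]-1,4-epoxy-5-hydroxy-8,10-bis(triethylsilyloxy)germacr-7(11)-en-12,6-olide
Conditions: BF3·OEt2 (2 equiv), 2,6-di-tert-butyl-4-methylpyridine (0.2 equiv), CH2Cl2, −78 °C, 23 added by syringe pump to a final 1 mM; aq. NaHCO3
Reagents that add atoms: none
Why: BF3 coordinates the C5 aldehyde, the silyloxyfuran attacks through its unsubstituted α-carbon C6 (the γ-carbon of the latent butenolide), and the resulting silyloxy-oxocarbenium ion gives up the TIPS group to fluoride, regenerating the C7=C11 butenolide. The reaction type is the vinylogous Mukaiyama aldol addition of 2-silyloxyfurans to aldehydes, run here intramolecularly. The new C5–C6 bond closes the ten-membered carbocycle (nine-membered when counted through the oxolane oxygen) in an exo-trig sense at the carbonyl carbon, an end-to-end closure favoured over oligomerisation by slow addition at high dilution. C5 is set by the aldehyde face that the tether, arriving from the opposite face of the trans-oxolane, can reach, and C6 by the open, antiperiplanar approach of furan and carbonyl; the anti adduct is drawn as the expected isomer, and neither centre needs control because both are removed in step 16. The selectivity that matters is γ over α attack, secured because C6 carries the largest HOMO coefficient and is unsubstituted whereas C11 is blocked by the silyloxymethyl group; chemoselectivity is secured because the aldehyde cannot enolise and the hindered silyl ethers at C8, C10 and C13 resist BF3 at −78 °C. The strain of bridging the trans-2,5 positions of the oxolane is the open question of the route and is placed in this step alone.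

Step 16
Reactants: 24 hydroxy butenolide
Product: 26 dienolide (1S,4S,5E,8S,10R)-13-[tert-butyl(diphenyl)silyloxy]-1,4-epoxy-8,10-bis(triethylsilyloxy)germacra-5,7(11)-dien-12,6-olide, via C5 mesylate 25 (not isolated)
Conditions: MsCl, Et3N, CH2Cl2, 0 °C; then DBU, 0 °C → rt
Reagents that add atoms: none
Why: Mesylation through sulfene followed by E1cB elimination: C6–H is vinylogously acidic, and the planar 2-oxidofuran intermediate expels mesylate to give the conjugated γ-ylidene butenolide, the ring holding C4 cis to C7 whatever the C5 and C6 configurations were.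

Step 17
Reactants: 26 dienolide
Product: 27 8,10-diol (1S,4S,5E,8S,10R)-13-[tert-butyl(diphenyl)silyloxy]-1,4-epoxy-8,10-dihydroxygermacra-5,7(11)-dien-12,6-olide
Conditions: HF·pyridine, pyridine, THF, 0 °C → rt
Reagents that add atoms: none
Why: Selective desilylation: buffered fluoride cleaves the secondary and tertiary TES ethers much faster than the primary TBDPS ether, and the non-basic medium avoids migration of the lactone to O8.

Step 18
Reactants: 27 8,10-diol; 28 angelic acid
Product: 30 8-O-angelate (1S,4S,5E,8S,10R)-8-angeloyloxy-13-[tert-butyl(diphenyl)silyloxy]-1,4-epoxy-10-hydroxygermacra-5,7(11)-dien-12,6-olide, via mixed anhydride 29 (not isolated)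
Conditions: 28, 2,4,6-trichlorobenzoyl chloride, Et3N, toluene, rt; then 27, toluene, 80 °C
Reagents that add atoms: none
Why: Yamaguchi-type esterification: the mixed anhydride acylates the secondary C8 hydroxyl on heating without a nucleophilic catalyst, conditions under which the Z geometry of the angelate should be kept; the tertiary C10 hydroxyl does not react.

Step 19
Reactants: 30 8-O-angelate
Product: 31 13-alcohol (1S,4S,5E,8S,10R)-8-angeloyloxy-1,4-epoxy-10,13-dihydroxygermacra-5,7(11)-dien-12,6-olide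
Conditions: HF·pyridine (excess), THF, 0 °C → rt
Reagents that add atoms: none
Why: Fluoride-mediated cleavage of the primary TBDPS ether; the two esters, the enol lactone and the tertiary alcohol are stable to HF·pyridine.

Step 20
Reactants: 31 13-alcohol
Product: 32 target (1S,4S,5E,8S,10R)-13-acetoxy-8-angeloyloxy-1,4-epoxy-10-hydroxygermacra-5,7(11)-dien-12,6-olide
Conditions: Ac2O, pyridine, CH2Cl2, 0 °C → rt
Reagents that add atoms: acetic anhydride, CC(=O)OC(C)=O
Why: Acetylation of the primary alcohol; the tertiary hydroxyl is not acylated under these conditions and no DMAP is used, so the angelate is not isomerised.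

Compound list
1 | (S)-(+)-linalool, (3S)-3,7-dimethylocta-1,6-dien-3-ol | CC(C)=CCC[C@@](C)(C=C)O | starting material
2 | (3S,6R)-6,7-epoxylinalool, (3S)-5-[(2R)-3,3-dimethyloxiran-2-yl]-3-methylpent-1-en-3-ol | CC1(C)O[C@@H]1CC[C@@](C)(C=C)O | intermediate (not isolated)
3 | trans-furanoid linalool oxide, 2-[(2S,5S)-5-ethenyl-5-methyloxolan-2-yl]propan-2-ol | CC(C)(O)[C@@H]1CC[C@@](C)(C=C)O1 | intermediate
4 | (2S,5S)-2-ethenyl-2-methyl-5-(prop-1-en-2-yl)oxolane | CC(=C)[C@@H]1CC[C@@](C)(C=C)O1 | intermediate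
5 | 2-[(2S,5S)-5-ethenyl-5-methyloxolan-2-yl]-2-methyloxirane, both epimers at the oxirane carbon | CC1(CO1)[C@@H]1CC[C@@](C)(C=C)O1 | intermediate (not isolated)
6 | 1-[(2S,5S)-5-ethenyl-5-methyloxolan-2-yl]ethan-1-one | CC(=O)[C@@H]1CC[C@@](C)(C=C)O1 | intermediate
7 | diethyl furan-3,4-dicarboxylate | CCOC(=O)c1cocc1C(=O)OCC | starting material
8 | furan-3,4-diyldimethanol | OCc1cocc1CO | intermediate
9 | [4-({[tert-butyl(diphenyl)silyl]oxy}methyl)furan-3-yl]methanol | OCc1cocc1CO[Si](c1ccccc1)(c1ccccc1)C(C)(C)C | intermediate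
10 | 4-({[tert-butyl(diphenyl)silyl]oxy}methyl)furan-3-carbaldehyde | O=Cc1cocc1CO[Si](c1ccccc1)(c1ccccc1)C(C)(C)C | intermediate
11 | 5-bromo-4-({[tert-butyl(diphenyl)silyl]oxy}methyl)furan-3-carbaldehyde | O=Cc1coc(Br)c1CO[Si](c1ccccc1)(c1ccccc1)C(C)(C)C | intermediate
12 | diisopinocampheylboron enolate of 6 (boron on the enolate oxygen, terminal CH2=) | B(OC(=C)[C@@H]1CC[C@@](C)(C=C)O1)([C@H]1C[C@H]2C[C@@H]([C@@H]1C)C2(C)C)[C@H]1C[C@H]2C[C@@H]([C@@H]1C)C2(C)C | intermediate (not isolated)
13 | diisopinocampheylboron aldolate of 14 (boron on the C8 oxygen) | B(O[C@@H](CC(=O)[C@@H]1CC[C@@](C)(C=C)O1)c1coc(Br)c1CO[Si](c1ccccc1)(c1ccccc1)C(C)(C)C)([C@H]1C[C@H]2C[C@@H]([C@@H]1C)C2(C)C)[C@H]1C[C@H]2C[C@@H]([C@@H]1C)C2(C)C | intermediate (not isolated)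
14 | (3S)-3-[5-bromo-4-({[tert-butyl(diphenyl)silyl]oxy}methyl)furan-3-yl]-1-[(2S,5S)-5-ethenyl-5-methyloxolan-2-yl]-3-hydroxypropan-1-one | O[C@@H](CC(=O)[C@@H]1CC[C@@](C)(C=C)O1)c1coc(Br)c1CO[Si](c1ccccc1)(c1ccccc1)C(C)(C)C | intermediate
15 | C8 triethylsilyl ether of 14 | CC[Si](CC)(CC)O[C@@H](CC(=O)[C@@H]1CC[C@@](C)(C=C)O1)c1coc(Br)c1CO[Si](c1ccccc1)(c1ccccc1)C(C)(C)C | intermediate
16 | (2R,4S)-4-[5-bromo-4-({[tert-butyl(diphenyl)silyl]oxy}methyl)furan-3-yl]-2-[(2S,5S)-5-ethenyl-5-methyloxolan-2-yl]-4-[(triethylsilyl)oxy]butan-2-ol | CC[Si](CC)(CC)O[C@@H](C[C@@](C)(O)[C@@H]1CC[C@@](C)(C=C)O1)c1coc(Br)c1CO[Si](c1ccccc1)(c1ccccc1)C(C)(C)C | intermediate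
17 | bis-TES ether of 16 (C8 and C10 O-triethylsilyl) | CC[Si](CC)(CC)O[C@@H](C[C@@](C)(O[Si](CC)(CC)CC)[C@@H]1CC[C@@](C)(C=C)O1)c1coc(Br)c1CO[Si](c1ccccc1)(c1ccccc1)C(C)(C)C | intermediate
18 | furyllithium from 17 (lithium in place of bromine) | CC[Si](CC)(CC)O[C@@H](C[C@@](C)(O[Si](CC)(CC)CC)[C@@H]1CC[C@@](C)(C=C)O1)c1coc([Li])c1CO[Si](c1ccccc1)(c1ccccc1)C(C)(C)C | intermediate (not isolated)
19 | lithium furyl(triisopropoxy)borate from 18 | CC[Si](CC)(CC)O[C@@H](C[C@@](C)(O[Si](CC)(CC)CC)[C@@H]1CC[C@@](C)(C=C)O1)c1coc([B-](OC(C)C)(OC(C)C)OC(C)C)c1CO[Si](c1ccccc1)(c1ccccc1)C(C)(C)C.[Li+] | intermediate (not isolated)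
20 | 3-({[tert-butyl(diphenyl)silyl]oxy}methyl)-4-{(1S,3R)-3-[(2S,5S)-5-ethenyl-5-methyloxolan-2-yl]-1,3-bis[(triethylsilyl)oxy]butyl}furan-2(5H)-one | CC[Si](CC)(CC)O[C@@H](C[C@@](C)(O[Si](CC)(CC)CC)[C@@H]1CC[C@@](C)(C=C)O1)C1=C(CO[Si](c2ccccc2)(c2ccccc2)C(C)(C)C)C(=O)OC1 | intermediate
21 | vicinal diol from the vinyl group of 20, both carbinol epimers | CC[Si](CC)(CC)O[C@@H](C[C@@](C)(O[Si](CC)(CC)CC)[C@@H]1CC[C@@](C)(C(O)CO)O1)C1=C(CO[Si](c2ccccc2)(c2ccccc2)C(C)(C)C)C(=O)OC1 | intermediate (not isolated)
22 | (2S,5S)-5-{(2R,4S)-4-[4-({[tert-butyl(diphenyl)silyl]oxy}methyl)-5-oxo-2,5-dihydrofuran-3-yl]-2,4-bis[(triethylsilyl)oxy]butan-2-yl}-2-methyloxolane-2-carbaldehyde | CC[Si](CC)(CC)O[C@@H](C[C@@](C)(O[Si](CC)(CC)CC)[C@@H]1CC[C@@](C)(C=O)O1)C1=C(CO[Si](c2ccccc2)(c2ccccc2)C(C)(C)C)C(=O)OC1 | intermediate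
23 | (2S,5S)-5-{(2R,4S)-4-[4-({[tert-butyl(diphenyl)silyl]oxy}methyl)-5-{[tri(propan-2-yl)silyl]oxy}furan-3-yl]-2,4-bis[(triethylsilyl)oxy]butan-2-yl}-2-methyloxolane-2-carbaldehyde (key-step precursor) | CC[Si](CC)(CC)O[C@@H](C[C@@](C)(O[Si](CC)(CC)CC)[C@@H]1CC[C@@](C)(C=O)O1)c1coc(O[Si](C(C)C)(C(C)C)C(C)C)c1CO[Si](c1ccccc1)(c1ccccc1)C(C)(C)C | intermediate
24 | (1S,4S,5S,6S,8S,10R)-13-[tert-butyl(diphenyl)silyloxy]-1,4-epoxy-5-hydroxy-8,10-bis(triethylsilyloxy)germacr-7(11)-en-12,6-olide (key-step product) | CC[Si](CC)(CC)O[C@H]1C[C@@](C)(O[Si](CC)(CC)CC)[C@@H]2CC[C@@](C)([C@@H](O)[C@H]3OC(=O)C(CO[Si](c4ccccc4)(c4ccccc4)C(C)(C)C)=C31)O2 | intermediate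
25 | 5-O-methanesulfonate of 24 | CC[Si](CC)(CC)O[C@H]1C[C@@](C)(O[Si](CC)(CC)CC)[C@@H]2CC[C@@](C)([C@@H](OS(C)(=O)=O)[C@H]3OC(=O)C(CO[Si](c4ccccc4)(c4ccccc4)C(C)(C)C)=C31)O2 | intermediate (not isolated)
26 | (1S,4S,5E,8S,10R)-13-[tert-butyl(diphenyl)silyloxy]-1,4-epoxy-8,10-bis(triethylsilyloxy)germacra-5,7(11)-dien-12,6-olide | CC[Si](CC)(CC)O[C@H]1C[C@@](C)(O[Si](CC)(CC)CC)[C@@H]2CC[C@@](C)(/C=C3/OC(=O)C(CO[Si](c4ccccc4)(c4ccccc4)C(C)(C)C)=C31)O2 | intermediate
27 | (1S,4S,5E,8S,10R)-13-[tert-butyl(diphenyl)silyloxy]-1,4-epoxy-8,10-dihydroxygermacra-5,7(11)-dien-12,6-olide | O[C@H]1C[C@@](C)(O)[C@@H]2CC[C@@](C)(/C=C3/OC(=O)C(CO[Si](c4ccccc4)(c4ccccc4)C(C)(C)C)=C31)O2 | intermediate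
28 | angelic acid, (2Z)-2-methylbut-2-enoic acid | C/C=C(/C)C(=O)O | starting material
29 | angelic 2,4,6-trichlorobenzoic anhydride | C/C=C(/C)C(=O)OC(=O)c1c(Cl)cc(Cl)cc1Cl | intermediate (not isolated)
30 | (1S,4S,5E,8S,10R)-8-angeloyloxy-13-[tert-butyl(diphenyl)silyloxy]-1,4-epoxy-10-hydroxygermacra-5,7(11)-dien-12,6-olide | C/C=C(/C)C(=O)O[C@H]1C[C@@](C)(O)[C@@H]2CC[C@@](C)(/C=C3/OC(=O)C(CO[Si](c4ccccc4)(c4ccccc4)C(C)(C)C)=C31)O2 | intermediate
31 | (1S,4S,5E,8S,10R)-8-angeloyloxy-1,4-epoxy-10,13-dihydroxygermacra-5,7(11)-dien-12,6-olide | C/C=C(/C)C(=O)O[C@H]1C[C@@](C)(O)[C@@H]2CC[C@@](C)(/C=C3/OC(=O)C(CO)=C31)O2 | intermediate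
32 | CNP0162854.1, (1S,4S,5E,8S,10R)-13-acetoxy-8-angeloyloxy-1,4-epoxy-10-hydroxygermacra-5,7(11)-dien-12,6-olide | C/C=C(/C)C(=O)O[C@H]1C[C@@](C)(O)[C@@H]2CC[C@@](C)(/C=C3/OC(=O)C(COC(C)=O)=C31)O2 | target

Total step count: 20 steps. Longest linear sequence: 17 steps (from 7 through steps 4–7 and 8–20; the branch from 1 is 3 steps and joins at step 8).

Steps most likely to fail

Step 15. What may go wrong: intermolecular aldol addition (oligomerisation), or no closure at all because the transition state cannot span the trans-2,5 positions of the oxolane; Lewis-acid ionisation at C13 is a lesser risk. Fallback, setting out from 22 and coming back at 26: the ring is closed by a base-mediated vinylogous Knoevenagel-type condensation instead. Compound 22 is held at about 1 mM in toluene with DBU (or piperidinium acetate) at 40–60 °C. The butenolide dienolate adds reversibly through C6 to the C5 aldehyde and the aldol loses water in the same flask by E1cB elimination. The closure is thus under thermodynamic control and is driven by formation of the conjugated dienolide, without silyl dienol ether, Lewis acid or mesylate. This fallback makes no compound outside the list (F0).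

Step 8. What may go wrong: poor facial selectivity at the aldehyde if the α-oxygenated stereocentre of the enolate opposes the isopinocampheyl ligands, with some epimerisation at C1 as a lesser risk. Fallback, setting out from 6 and 11 and coming back at 17: C8 is set by a hydroxyl-directed ketone reduction instead of in the C–C bond formation. The lithium enolate of 6 (LiN(iPr)2, THF, −78 °C) is added to 11 to give the C8-epimeric β-hydroxy ketone F1. Silylation (TESCl, imidazole) gives the epimeric silyl ether F2, and MeMgBr under the chelate control of step 10 gives the tertiary alcohol F3. AcOH/THF/H2O removes the secondary silyl ether to give the epimeric diol F4, and MnO2 oxidises only the furylic carbinol to the single furyl ketone F5. Narasaka–Prasad reduction (Et2BOMe, NaBH4, THF/MeOH, −78 °C) then proceeds through a boron chelate with the oxolanyl group equatorial and axial hydride delivery, and should give the 1,3-syn (8S,10R) diol F6. TESOTf (2.5 equiv) and 2,6-lutidine convert F6 into 17.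

Step 18. What may go wrong: isomerisation of the Z acyl donor to the E (tiglate) isomer during activation, sluggish acylation of the hindered C8 hydroxyl, or migration of the lactone to O8 on heating with base. Fallback, setting out from 27 and coming back at 30: the angelate is built on the substrate instead of being transferred. The C8 hydroxyl of 27 is esterified with 2-[bis(2,2,2-trifluoroethoxy)phosphoryl]propanoic acid (EDC·HCl, DMAP, CH2Cl2, rt) to give the phosphonopropanoate ester F7. A Still–Gennari olefination (KN(SiMe3)2, 18-crown-6, THF, −78 °C; acetaldehyde) then forms the Z-configured 2-methylbut-2-enoate directly, giving 30.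

Further compounds
F0 | step 15 | none | none
F1 | step 8 | C8-epimeric β-hydroxy ketone, 3-[5-bromo-4-({[tert-butyl(diphenyl)silyl]oxy}methyl)furan-3-yl]-1-[(2S,5S)-5-ethenyl-5-methyloxolan-2-yl]-3-hydroxypropan-1-one | OC(CC(=O)[C@@H]1CC[C@@](C)(C=C)O1)c1coc(Br)c1CO[Si](c1ccccc1)(c1ccccc1)C(C)(C)C
F2 | step 8 | C8-epimeric triethylsilyl ether of F1 | CC[Si](CC)(CC)OC(CC(=O)[C@@H]1CC[C@@](C)(C=C)O1)c1coc(Br)c1CO[Si](c1ccccc1)(c1ccccc1)C(C)(C)C
F3 | step 8 | (10R) tertiary alcohol, C8-epimeric, from methyl addition to F2 | CC[Si](CC)(CC)OC(C[C@@](C)(O)[C@@H]1CC[C@@](C)(C=C)O1)c1coc(Br)c1CO[Si](c1ccccc1)(c1ccccc1)C(C)(C)C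
F4 | step 8 | (10R) 8,10-diol, C8-epimeric | OC(C[C@@](C)(O)[C@@H]1CC[C@@](C)(C=C)O1)c1coc(Br)c1CO[Si](c1ccccc1)(c1ccccc1)C(C)(C)C
F5 | step 8 | (3R)-1-[5-bromo-4-({[tert-butyl(diphenyl)silyl]oxy}methyl)furan-3-yl]-3-[(2S,5S)-5-ethenyl-5-methyloxolan-2-yl]-3-hydroxybutan-1-one | O=C(C[C@@](C)(O)[C@@H]1CC[C@@](C)(C=C)O1)c1coc(Br)c1CO[Si](c1ccccc1)(c1ccccc1)C(C)(C)C
F6 | step 8 | (1S,3R)-1-[5-bromo-4-({[tert-butyl(diphenyl)silyl]oxy}methyl)furan-3-yl]-3-[(2S,5S)-5-ethenyl-5-methyloxolan-2-yl]butane-1,3-diol | O[C@@H](C[C@@](C)(O)[C@@H]1CC[C@@](C)(C=C)O1)c1coc(Br)c1CO[Si](c1ccccc1)(c1ccccc1)C(C)(C)C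
F7 | step 18 | 8-O-{2-[bis(2,2,2-trifluoroethoxy)phosphoryl]propanoyl} ester of 27, both epimers at the phosphonate carbon | CC(C(=O)O[C@H]1C[C@@](C)(O)[C@@H]2CC[C@@](C)(/C=C3/OC(=O)C(CO[Si](c4ccccc4)(c4ccccc4)C(C)(C)C)=C31)O2)P(=O)(OCC(F)(F)F)OCC(F)(F)F
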